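## Structural features

The target is a trimer of coniferyl alcohol: three guaiacyl-type benzene rings (A, B, C) and two 2-aryl-3-hydroxymethyl-7-methoxy-2,3-dihydrobenzofurans, unit 1 fused to ring B and unit 2 fused to ring C. Ring A (4-hydroxy-3-methoxyphenyl) sits on C2 of unit 1. Ring B is both the benzo ring of unit 1 and, through its C5, the aryl group on C2' of unit 2. Ring C carries the (E)-3-hydroxyprop-1-enyl chain at C5', para to O1'. The four stereocentres form two vicinal pairs, C2/C3 (2R,3S) and C2'/C3' (2'R,3'S), both trans; ring B insulates the pairs, so neither can relay its configuration to the other. The fragile groups are the free phenol of ring A (easily oxidized), the cinnamyl alcohol (allylic ionization under acid) and the benzylic ether carbons C2 and C2', each para to an oxygen (acid-induced ring opening, hydrogenolysis). The real difficulty is to build the same trans ring twice on two different arenes with independent absolute control, while three primary alcohols and a phenol are kept apart. The key step uses the fact that C2' is benzylic to ring B and para to the ring B oxygen that later becomes O1. While unit 1 is not yet built, that oxygen can be a free phenol, so ring B can be oxidized to a para-quinone methide whose exocyclic carbon is C2', and the ring C oxygen ortho to the C3' branch can then close O1'–C2'.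

## Logic of the disconnections

25 to 24. No skeletal bond is cut. The allylic alcohol, the C9' hydroxyl and the ring A phenol are traced back to an enoate and two pivalates. The acid-sensitive cinnamyl alcohol and the oxidizable phenol then appear only in the last operation, and one hydride step unveils all of them. The forward step must reduce the enoate 1,2 and cleave two hindered esters without touching the benzylic ethers.

24 to 23 to 22. The C=C bond of the C5' side chain is cut back to the formyl group of 22, and the C9 hydroxyl is traced to an N–O alkoxyamine. The formyl group is the substituent the key step needs on ring C, so it is carried unchanged from 14 to 22; the N–O bond is reduced only after the aldehyde is gone, because zinc would attack it. The demands are an E-selective olefination and an N–O cleavage that spares the enoate.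

22 to 21. The C3–C3a bond and the C9–O bond are cut. An aryl radical at C3a closes onto a vinyl group faster than bimolecular traps can act, and the C9 radical left behind accepts oxygen; the iodine needed is already present from 1. Unit 1 is reduced to an aryl iodide and an allyl ether, and C3 need not be preset. The forward step must induce trans geometry from C2 and must outrun capture of the aryl radical and a 1,5-hydrogen shift.

21 to 16 plus 20. The O1–C2 ether bond is cut. This pairs a phenol with a cinnamyl electrophile and lets a chiral catalyst set C2 regardless of the distant C2'/C3' pair. The gain is convergence: ring A arrives as a three-step fragment. The demand is branched and enantioselective attack by a hindered 2,6-disubstituted aryloxide, with no re-ionization of the product.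

20 to 19 to 18 to 17. Only acyl and redox adjustments: the carbonate leaving group, the allylic alcohol and the phenol ester are traced to a commercial enal. The phenol ester must survive the hydride reduction of the aldehyde.

16 to 14 through 15. The O1'–C2' bond is cut. C2' is para-benzylic to the free phenol of ring B, so oxidation makes C2' electrophilic exactly where O1' must bond, with no leaving group and no preset stereocentre at C2'. The dihydrofuran ring opens to a 1,2-diarylpropane with one stereocentre, and the iodine stays as the handle for unit 1. The forward step must oxidize only the ring B phenol, close trans, and stop before the product phenol is oxidized again.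

14 to 13 to 12 to 11, then 11 to 10 plus 4. After protecting-group and oxidation-level changes, the C2'–C3' bond is cut. C3' lies alpha to a carbonyl at the C9' position of an arylacetic acid, so an auxiliary-controlled enolate alkylation sets it. Two aryl pieces of similar size result. The demands are high facial selectivity, no epimerization of the acidic alpha-aryl centre, and protecting groups that all fall in one acid step.

10 to 7 plus 8, then 7 to 6 to 5 to 2. The N-acyl bond and the ring C aryl–CH2 bond are cut. The iodine of 2 stands exactly where the acetic acid chain is needed, so ring C comes from the same compound as ring B. The coupling must tolerate an acetal and an ortho-alkoxy group.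

4 to 3 to 2 to 1. Functional-group changes only (bromide from alcohol from aldehyde; phenol protection). The bromination must be neutral because of the acid-labile phenol ether.

## Other disconnections considered

Alternative 1: The cut is C2'–C3' of unit 2, made late. Diazo ester A1 (ring C aryldiazoacetate with a chiral lactamide ester, its phenol oxygen benzylated by C5 of finished unit 1) would be decomposed by Rh2(DOSP)4, catalyst and lactamide each being the enantiomer that delivers 2'R. The dirhodium carbene would insert 1,5 into an OCH2 hydrogen and close the dihydrofuran ring to give A2.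
- In its favour: ring C is attached by a plain O-benzylation, no free phenol or oxidant is involved, and one catalytic step makes a C–C bond and both stereocentres of unit 2. On stereocentres per step and on late convergence this plan is the better one; the chosen plan makes one C–O bond and one stereocentre in its key step and needs an auxiliary alkylation beforehand.
- Against it here: insertions of this type often favour the cis ester kinetically, so an epimerization at C3' would be needed. Catalyst and lactamide must be matched. The electron-rich rings A and B offer competing cyclopropanation and aromatic substitution. Diazo transfer must be run on an elaborated intermediate.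
- After the step, the ester must be reduced, the bromide turned into the propenol, and two silyl ethers removed. Unit 1 must already exist, and this step does not help to make it.
- Comparison: the chosen plan relies on substrate electronics, a cheap oxidant and a thermodynamically favoured trans ring; Alternative 1 relies on a chiral catalyst against a kinetic cis preference. In step count the two are about equal once unit 1 and the post-insertion adjustments are counted.

Alternative 2: The cut is C3–C3a (with C9–O) of unit 1. The aryl radical from iodide A3 (generated by fac-Ir(ppy)3 photoreduction or a silane) would close 5-exo onto the vinyl group of the (R)-1-arylallyl ether, and TEMPO would trap the C9 radical to give A4.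
- In its favour: the closure is fast and neutral and installs the C9 oxygen in the same step. The chosen plan uses the same closure in step 17, so on this bond the two plans are equal.
- A point where it is better: A3 already carries the finished propenol as a silyl ether, so no olefination follows the cyclization.
- Against it as the central idea: it sets only C3, by substrate control from a C2 that must come from an earlier enantioselective etherification. It says nothing about unit 2, which needs its own solution. The styrenyl silyl ether of A3 is exposed to radicals and, under photocatalysis, to E/Z isomerization by energy transfer. Three kinds of protecting group must be removed at the end.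
- Comparison: the two plans are complementary, not competing. The chosen plan keeps this radical closure for unit 1 and supplies the missing answer for unit 2; the endgame step counts are equal.

Alternative 3: The cut is C3'–C3a', the reverse of a 1,2-aryl shift. (R)-Flavanone A5, whose 2-aryl group is ring B of finished unit 1, would be treated with PhI(OAc)2 and H2SO4 in trimethyl orthoformate. Migration of C4a would contract the pyranone to the methyl trans-2,3-dihydrobenzofuran-3-carboxylate A6.
- In its favour: flavanones come easily from chalcones, and the aldehyde needed on C5 of unit 1 is a natural oxidation level. The shift is stereospecific, so C3' follows from C2' without extra reagent control. That equals the chosen plan, where C2' follows from C3'. For racemic material this route would be the shorter one.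
- Against it here: electron-rich 2-aryl flavanones equilibrate with their chalcones, so the configuration at C2 of A5 is at risk. The step runs in strong acid with a hypervalent iodine oxidant, in the presence of three electron-rich arenes and the acid-labile benzylic ether at C2 of unit 1. The ester must then be reduced and the bromide converted into the propenol.
- Comparison: Alternative 3 makes a C–C bond of the ring where the chosen plan makes a C–O bond. It works through cations in strong acid; the chosen plan works through a neutral oxidation. Its step-count advantage is lost once the single enantiomer is required.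

Key step: step 12

Remark on locants: unprimed numbers refer to unit 1 (ring B, bearing ring A), primed numbers to unit 2 (ring C); C9 and C9' are the hydroxymethyl carbons; pivalate means 2,2-dimethylpropanoate.

Remark on configuration: a re-derivation of the descriptors shows that the (4S)-benzyl auxiliary gives (S) at C3' in 11 to 14 and that (S)-14 maps onto (2'R,3'S)-16, so no structure needed correcting.

Remark on the precursor: 14 is made only at the moment of use. Its two phenols and its formyl group are released together in step 11, and both of its aryl halves are drawn from 2.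

Remark on the ligand: the sense of induction of the phosphoramidite in step 16 is to be fixed on a model phenol; both antipodes are commercial, and the one that gives the (R) ether is used.

## Steps

Step 1
Reactants: 1 5-iodovanillin
Product: 2 3-iodo-5-methoxy-4-(methoxymethoxy)benzaldehyde
Conditions: MOMCl, i-Pr2NEt, CH2Cl2, 0 °C to rt
Reagents that add atoms: chloromethyl methyl ether, COCCl
Why: O-alkylation of an acidic, hindered phenol with a reactive alpha-chloro ether (Williamson type). The MOM ether withstands hydride, enolates, organozinc and base and falls with acid together with the later acetal; 2 serves both aryl fragments.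

Step 2
Reactants: 2 3-iodo-5-methoxy-4-(methoxymethoxy)benzaldehyde
Product: 3 [3-iodo-5-methoxy-4-(methoxymethoxy)phenyl]methanol
Conditions: NaBH4, MeOH/THF, 0 °C
Reagents that add atoms: none
Why: Borohydride reduction of an aromatic aldehyde; the aryl iodide and the MOM ether are inert.

Step 3
Reactants: 3 [3-iodo-5-methoxy-4-(methoxymethoxy)phenyl]methanol
Product: 4 5-(bromomethyl)-1-iodo-3-methoxy-2-(methoxymethoxy)benzene
Conditions: CBr4, PPh3, CH2Cl2, 0 °C
Reagents that add atoms: tetrabromomethane, BrC(Br)(Br)Br
Why: Appel bromination under neutral conditions, so the acid-labile MOM ether should survive. The electron-rich benzylic bromide is to be used without long storage.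

Step 4
Reactants: 2 3-iodo-5-methoxy-4-(methoxymethoxy)benzaldehyde
Product: 5 2-[3-iodo-5-methoxy-4-(methoxymethoxy)phenyl]-5,5-dimethyl-1,3-dioxane
Conditions: 2,2-dimethylpropane-1,3-diol, HC(OMe)3, PPTS (cat.), CH2Cl2, rt
Reagents that add atoms: 2,2-dimethylpropane-1,3-diol, OCC(C)(C)CO
Why: Acid-catalysed acetalization driven by the orthoformate at room temperature, mild enough to spare the aryl MOM ether. The cyclic acetal masks the aldehyde against the zinc enolate, the imide enolate and LiBH4 and is sturdier on work-up than a dimethyl acetal.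

Step 5
Reactants: 5 2-[3-iodo-5-methoxy-4-(methoxymethoxy)phenyl]-5,5-dimethyl-1,3-dioxane
Product: 6 ethyl 2-[5-(5,5-dimethyl-1,3-dioxan-2-yl)-3-methoxy-2-(methoxymethoxy)phenyl]acetate
Conditions: BrZnCH2CO2Et, Pd(dba)2 (cat.), XPhos (cat.), THF, rt to 50 °C
Reagents that add atoms: ethyl 2-(bromozincio)acetate (Reformatsky reagent), CCOC(=O)C[Zn]Br
Why: Negishi-type alpha-arylation of a zinc ester enolate: oxidative addition of the C–I bond to zerovalent palladium, transmetalation of the Reformatsky reagent, reductive elimination. The nearly neutral organozinc tolerates acetal and MOM ether and cannot self-condense as a lithium enolate could.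

Step 6
Reactants: 6 ethyl 2-[5-(5,5-dimethyl-1,3-dioxan-2-yl)-3-methoxy-2-(methoxymethoxy)phenyl]acetate
Product: 7 2-[5-(5,5-dimethyl-1,3-dioxan-2-yl)-3-methoxy-2-(methoxymethoxy)phenyl]acetic acid
Conditions: LiOH, THF/MeOH/H2O, rt; then 1 M HCl to pH 4, 0 °C
Reagents that add atoms: lithium hydroxide (hydroxide oxygen), [Li+].[OH-]
Why: Ester saponification; base is harmless to acetal and MOM ether, and acidification is stopped at pH 4 in the cold so that neither is hydrolysed.

Step 7
Reactants: 7 2-[5-(5,5-dimethyl-1,3-dioxan-2-yl)-3-methoxy-2-(methoxymethoxy)phenyl]acetic acid; 8 (S)-4-benzyl-2-oxazolidinone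
Product: 10 (4S)-4-benzyl-3-{2-[5-(5,5-dimethyl-1,3-dioxan-2-yl)-3-methoxy-2-(methoxymethoxy)phenyl]acetyl}-1,3-oxazolidin-2-one, via mixed pivalic anhydride 9 (not isolated)
Conditions: PivCl, Et3N, THF, −20 °C; then 8, LiCl, −20 °C to rt
Reagents that add atoms: none
Why: N-acylation of the oxazolidinone through the mixed pivalic anhydride with LiCl/Et3N activation. No strong base is present, so the acidic arylacetyl unit is not driven to a ketene, and attack occurs at the less hindered arylacetyl carbonyl of 9.

Step 8
Reactants: 10 (4S)-4-benzyl-3-(arylacetyl)oxazolidinone of ring C; 4 5-(bromomethyl)-1-iodo-3-methoxy-2-(methoxymethoxy)benzene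
Product: 11 (4S)-4-benzyl-3-{(2S)-2-[5-(5,5-dimethyl-1,3-dioxan-2-yl)-3-methoxy-2-(methoxymethoxy)phenyl]-3-[3-iodo-5-methoxy-4-(methoxymethoxy)phenyl]propanoyl}-1,3-oxazolidin-2-one
Conditions: NaN(SiMe3)2, THF, −78 °C; then 4, −78 to −30 °C
Reagents that add atoms: none
Why: Evans alkylation: the chelated sodium (Z)-enolate is shielded on one face by the C4 benzyl group and the benzylic bromide enters from the other, which sets the future C3' as (S). Low temperature and short exposure to base guard the acidic alpha-aryl centre against epimerization.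

Step 9
Reactants: 11 alkylated (4S)-imide
Product: 12 (2S)-2-[5-(5,5-dimethyl-1,3-dioxan-2-yl)-3-methoxy-2-(methoxymethoxy)phenyl]-3-[3-iodo-5-methoxy-4-(methoxymethoxy)phenyl]propan-1-ol
Conditions: LiBH4, MeOH (1 equiv), THF, 0 °C
Reagents that add atoms: none
Why: Reductive cleavage of the N-acyl oxazolidinone at the exocyclic carbonyl should give the primary alcohol and return the auxiliary. Once the carbonyl is gone, C3' can no longer epimerize.

Step 10
Reactants: 12 (2S)-2,3-diarylpropan-1-ol
Product: 13 (2S)-2-[5-(5,5-dimethyl-1,3-dioxan-2-yl)-3-methoxy-2-(methoxymethoxy)phenyl]-3-[3-iodo-5-methoxy-4-(methoxymethoxy)phenyl]propyl pivalate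
Conditions: PivCl, pyridine, DMAP (cat.), CH2Cl2, 0 °C to rt
Reagents that add atoms: pivaloyl chloride, CC(C)(C)C(=O)Cl
Why: Acylation of the only free hydroxyl. The bulky pivalate resists acid, Ag2O, aryloxide and radical conditions, biases the ring closure towards trans, and is removed by the final hydride step.

Step 11
Reactants: 13 fully protected (2S)-2,3-diarylpropyl pivalate
Product: 14 (2S)-2-(5-formyl-2-hydroxy-3-methoxyphenyl)-3-(4-hydroxy-3-iodo-5-methoxyphenyl)propyl pivalate
Conditions: 2 M aq. HCl, THF, 45 °C
Reagents that add atoms: water, O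
Why: Acid hydrolysis removes both MOM ethers and the dioxane acetal in one operation; pivalate, aryl iodide and C3' (no carbonyl attached) are stable. Both phenols and the formyl group are set free only here, directly before the oxidation.

Step 12
Reactants: 14 (2S)-2-(5-formyl-2-hydroxy-3-methoxyphenyl)-3-(4-hydroxy-3-iodo-5-methoxyphenyl)propyl pivalate
Product: 16 [(2R,3S)-5-formyl-2-(4-hydroxy-3-iodo-5-methoxyphenyl)-7-methoxy-2,3-dihydro-1-benzofuran-3-yl]methyl pivalate, via para-quinone methide 15 (not isolated)
Conditions: Ag2O (1.1 equiv), 4 Å molecular sieves, dry CH2Cl2, rt, dark; filtered as soon as 14 is consumed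
Reagents that add atoms: none
Why: Ag2O takes two electrons and two protons from the ring B phenol (phenoxyl radical, then loss of a C2' hydrogen) to give para-quinone methide 15, whose exocyclic carbon is C2'. The ring C hydroxyl then adds to C2' in a 5-exo-trig conjugate addition, forming O1'–C2' and the dihydrofuran ring of unit 2 while ring B rearomatizes to the iodophenol. The closest known reaction types are the Ag2O oxidation of 2,6-disubstituted 4-alkylphenols to para-quinone methides and the phenol-to-quinone-methide closure that ends biomimetic phenylcoumaran formation. The new stereocentre C2' is controlled by C3' from step 8: the oxygen should attack the methide face that places the quinoid ring anti to the pivaloyloxymethyl group, giving the 2',3'-trans ring (2'R,3'S), which is also the more stable isomer. The step needs oxidation of ring B only: the ring C phenol is deactivated by its para-formyl group, and the ortho positions of ring B are blocked by iodine and methoxy, which shuts off radical coupling. About one equivalent of oxidant in a dry, non-nucleophilic solvent should prevent a second oxidation of 16 towards the benzofuran, oxidation of the aldehyde, and addition of water to 15. The intramolecular capture should be faster than tautomerization of 15 to a stilbene, which would erase C3'.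

Step 13
Reactants: 17 coniferyl aldehyde ((E)-4-hydroxy-3-methoxycinnamaldehyde)
Product: 18 2-methoxy-4-[(E)-3-oxoprop-1-enyl]phenyl pivalate
Conditions: PivCl, Et3N, DMAP (cat.), CH2Cl2, 0 °C
Reagents that add atoms: pivaloyl chloride, CC(C)(C)C(=O)Cl
Why: Phenol acylation. The pivalate lowers the electron density of ring A (less ionization of the later branched ether), resists aryloxide and methoxide, and falls in the final hydride step.

Step 14
Reactants: 18 2-methoxy-4-[(E)-3-oxoprop-1-enyl]phenyl pivalate
Product: 19 4-[(E)-3-hydroxyprop-1-enyl]-2-methoxyphenyl pivalate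
Conditions: NaBH4, CeCl3·7H2O, MeOH, −20 °C
Reagents that add atoms: none
Why: Luche 1,2-reduction of the enal; the hindered aryl pivalate should survive the short, cold exposure.

Step 15
Reactants: 19 4-[(E)-3-hydroxyprop-1-enyl]-2-methoxyphenyl pivalate
Product: 20 (E)-3-(3-methoxy-4-pivaloyloxyphenyl)prop-2-enyl methyl carbonate
Conditions: ClCO2Me, pyridine, CH2Cl2, 0 °C
Reagents that add atoms: methyl chloroformate, COC(=O)Cl
Why: Standard carbonate formation of a primary allylic alcohol, giving the leaving group for the allylic substitution.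

Step 16
Reactants: 16 iodophenol of unit 2; 20 (E)-3-(3-methoxy-4-pivaloyloxyphenyl)prop-2-enyl methyl carbonate
Product: 21 [(2R,3S)-5-formyl-2-{3-iodo-5-methoxy-4-[(1R)-1-(3-methoxy-4-pivaloyloxyphenyl)prop-2-enyloxy]phenyl}-7-methoxy-2,3-dihydro-1-benzofuran-3-yl]methyl pivalate
Conditions: LiN(SiMe3)2 (1.0 equiv), THF, −78 °C to rt; then 20, [Ir(cod)Cl]2 (2 mol%), O,O'-(1,1'-binaphthalene-2,2'-diyl) N,N-bis(1-phenylethyl)phosphoramidite (4 mol%, antipode giving the R ether, pre-activated with n-PrNH2), THF, rt to 40 °C
Reagents that add atoms: none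
Why: Iridium-catalysed allylic etherification: the cyclometalated iridium phosphoramidite complex ionizes the carbonate to an allyl complex, and the lithium aryloxide attacks its aryl-substituted terminus to give the branched ether. The catalyst, not the remote C2'/C3' pair, sets the new centre (future C2) as (R); aldehyde, aryl iodide and pivalates are inert.

Step 17
Reactants: 21 aryl iodide (R)-1-arylallyl ether
Product: 22 [(2R,3S)-5-formyl-7-methoxy-2-{(2R,3S)-7-methoxy-2-(3-methoxy-4-pivaloyloxyphenyl)-3-[(2,2,6,6-tetramethylpiperidin-1-yl)oxymethyl]-2,3-dihydro-1-benzofuran-5-yl}-2,3-dihydro-1-benzofuran-3-yl]methyl pivalate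
Conditions: Bu3SnH (portionwise), TEMPO (excess), toluene, 70 °C
Reagents that add atoms: TEMPO, CC1(C)CCCC(C)(C)N1[O]
Why: Aryl radical–alkene cyclization with nitroxide trapping: the stannyl radical (from Bu3SnH and TEMPO) abstracts iodine, the aryl radical closes 5-exo-trig onto the vinyl group faster than any bimolecular capture, and TEMPO traps the primary C9 radical. C3 should form trans to the C2 aryl group because the transition state that keeps the terminal CH2 away from ring A (allylic strain) is preferred, giving (2R,3S).

Step 18
Reactants: 22 aldehyde alkoxyamine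
Product: 23 ethyl (E)-3-[(2R,3S)-7-methoxy-2-{(2R,3S)-7-methoxy-2-(3-methoxy-4-pivaloyloxyphenyl)-3-[(2,2,6,6-tetramethylpiperidin-1-yl)oxymethyl]-2,3-dihydro-1-benzofuran-5-yl}-3-(pivaloyloxymethyl)-2,3-dihydro-1-benzofuran-5-yl]prop-2-enoate
Conditions: Ph3P=CHCO2Et, toluene, 70 °C
Reagents that add atoms: ethyl (triphenylphosphoranylidene)acetate, CCOC(=O)C=P(c1ccccc1)(c1ccccc1)c1ccccc1
Why: Wittig olefination with a stabilized ylide, which should give the (E)-enoate under neutral conditions; the primary alkoxyamine and both pivalates are stable at this temperature.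

Step 19
Reactants: 23 enoate alkoxyamine
Product: 24 ethyl (E)-3-[(2R,3S)-2-{(2R,3S)-3-(hydroxymethyl)-7-methoxy-2-(3-methoxy-4-pivaloyloxyphenyl)-2,3-dihydro-1-benzofuran-5-yl}-7-methoxy-3-(pivaloyloxymethyl)-2,3-dihydro-1-benzofuran-5-yl]prop-2-enoate
Conditions: Zn, AcOH/THF/H2O, 60 °C
Reagents that add atoms: none
Why: Reductive N–O cleavage of the alkoxyamine by zinc in acetic acid releases the C9 alcohol. It is done at the enoate stage because the aldehyde of 22 and the cinnamyl alcohol of 25 would not tolerate warm acid and zinc.

Step 20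
Reactants: 24 enoate bis-pivalate alcohol
Product: 25 4-[(2R,3S)-3-(hydroxymethyl)-5-[(2R,3S)-3-(hydroxymethyl)-5-[(E)-3-hydroxyprop-1-enyl]-7-methoxy-2,3-dihydro-1-benzofuran-2-yl]-7-methoxy-2,3-dihydro-1-benzofuran-2-yl]-2-methoxyphenol (CNP0250921.1)
Conditions: i-Bu2AlH (excess), CH2Cl2, −78 to 0 °C; aq. potassium sodium tartrate
Reagents that add atoms: none
Why: The aluminium hydride reduces the enoate 1,2 to the allylic alcohol and cleaves the alkyl and the aryl pivalate reductively in the same operation. No acid or strong base meets the cinnamyl alcohol or the benzylic ethers, and no stereocentre is touched.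

## Compound list

1 | 5-iodovanillin | COc1cc(C=O)cc(I)c1O | starting material
2 | 3-iodo-5-methoxy-4-(methoxymethoxy)benzaldehyde | COCOc1c(I)cc(C=O)cc1OC | intermediate
3 | [3-iodo-5-methoxy-4-(methoxymethoxy)phenyl]methanol | COCOc1c(I)cc(CO)cc1OC | intermediate
4 | 5-(bromomethyl)-1-iodo-3-methoxy-2-(methoxymethoxy)benzene | COCOc1c(I)cc(CBr)cc1OC | intermediate
5 | 2-[3-iodo-5-methoxy-4-(methoxymethoxy)phenyl]-5,5-dimethyl-1,3-dioxane | COCOc1c(I)cc(C2OCC(C)(C)CO2)cc1OC | intermediate
6 | ethyl 2-[5-(5,5-dimethyl-1,3-dioxan-2-yl)-3-methoxy-2-(methoxymethoxy)phenyl]acetate | CCOC(=O)Cc1cc(C2OCC(C)(C)CO2)cc(OC)c1OCOC | intermediate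
7 | 2-[5-(5,5-dimethyl-1,3-dioxan-2-yl)-3-methoxy-2-(methoxymethoxy)phenyl]acetic acid | OC(=O)Cc1cc(C2OCC(C)(C)CO2)cc(OC)c1OCOC | intermediate
8 | (S)-4-benzyl-2-oxazolidinone | O=C1N[C@@H](Cc2ccccc2)CO1 | starting material
9 | 2-[5-(5,5-dimethyl-1,3-dioxan-2-yl)-3-methoxy-2-(methoxymethoxy)phenyl]acetic pivalic anhydride (not isolated) | CC(C)(C)C(=O)OC(=O)Cc1cc(C2OCC(C)(C)CO2)cc(OC)c1OCOC | intermediate
10 | (4S)-4-benzyl-3-{2-[5-(5,5-dimethyl-1,3-dioxan-2-yl)-3-methoxy-2-(methoxymethoxy)phenyl]acetyl}-1,3-oxazolidin-2-one | O=C(Cc1cc(C2OCC(C)(C)CO2)cc(OC)c1OCOC)N1[C@@H](Cc2ccccc2)COC1=O | intermediate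
11 | (4S)-4-benzyl-3-{(2S)-2-[5-(5,5-dimethyl-1,3-dioxan-2-yl)-3-methoxy-2-(methoxymethoxy)phenyl]-3-[3-iodo-5-methoxy-4-(methoxymethoxy)phenyl]propanoyl}-1,3-oxazolidin-2-one | O=C([C@@H](Cc1cc(OC)c(OCOC)c(I)c1)c1cc(C2OCC(C)(C)CO2)cc(OC)c1OCOC)N1[C@@H](Cc2ccccc2)COC1=O | intermediate
12 | (2S)-2-[5-(5,5-dimethyl-1,3-dioxan-2-yl)-3-methoxy-2-(methoxymethoxy)phenyl]-3-[3-iodo-5-methoxy-4-(methoxymethoxy)phenyl]propan-1-ol | OC[C@@H](Cc1cc(OC)c(OCOC)c(I)c1)c1cc(C2OCC(C)(C)CO2)cc(OC)c1OCOC | intermediate
13 | (2S)-2-[5-(5,5-dimethyl-1,3-dioxan-2-yl)-3-methoxy-2-(methoxymethoxy)phenyl]-3-[3-iodo-5-methoxy-4-(methoxymethoxy)phenyl]propyl pivalate | CC(C)(C)C(=O)OC[C@@H](Cc1cc(OC)c(OCOC)c(I)c1)c1cc(C2OCC(C)(C)CO2)cc(OC)c1OCOC | intermediate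
14 | (2S)-2-(5-formyl-2-hydroxy-3-methoxyphenyl)-3-(4-hydroxy-3-iodo-5-methoxyphenyl)propyl pivalate | O=Cc1cc(OC)c(O)c([C@@H](COC(=O)C(C)(C)C)Cc2cc(OC)c(O)c(I)c2)c1 | intermediate
15 | (2S)-2-(5-formyl-2-hydroxy-3-methoxyphenyl)-3-(3-iodo-5-methoxy-4-oxocyclohexa-2,5-dien-1-ylidene)propyl pivalate, the para-quinone methide (alkene geometry not defined; not isolated) | COC1=CC(=C[C@H](COC(=O)C(C)(C)C)c2cc(C=O)cc(OC)c2O)C=C(I)C1=O | intermediate
16 | [(2R,3S)-5-formyl-2-(4-hydroxy-3-iodo-5-methoxyphenyl)-7-methoxy-2,3-dihydro-1-benzofuran-3-yl]methyl pivalate | Oc1c(OC)cc(cc1I)[C@@H]1Oc2c(OC)cc(C=O)cc2[C@H]1COC(=O)C(C)(C)C | intermediate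
17 | coniferyl aldehyde, (E)-4-hydroxy-3-methoxycinnamaldehyde | COc1cc(/C=C/C=O)ccc1O | starting material
18 | 2-methoxy-4-[(E)-3-oxoprop-1-enyl]phenyl pivalate | COc1cc(/C=C/C=O)ccc1OC(=O)C(C)(C)C | intermediate
19 | 4-[(E)-3-hydroxyprop-1-enyl]-2-methoxyphenyl pivalate | COc1cc(/C=C/CO)ccc1OC(=O)C(C)(C)C | intermediate
20 | (E)-3-(3-methoxy-4-pivaloyloxyphenyl)prop-2-enyl methyl carbonate | COc1cc(/C=C/COC(=O)OC)ccc1OC(=O)C(C)(C)C | intermediate
21 | [(2R,3S)-5-formyl-2-{3-iodo-5-methoxy-4-[(1R)-1-(3-methoxy-4-pivaloyloxyphenyl)prop-2-enyloxy]phenyl}-7-methoxy-2,3-dihydro-1-benzofuran-3-yl]methyl pivalate | C=C[C@@H](Oc1c(OC)cc(cc1I)[C@@H]1Oc2c(OC)cc(C=O)cc2[C@H]1COC(=O)C(C)(C)C)c1ccc(OC(=O)C(C)(C)C)c(OC)c1 | intermediate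
22 | [(2R,3S)-5-formyl-7-methoxy-2-{(2R,3S)-7-methoxy-2-(3-methoxy-4-pivaloyloxyphenyl)-3-[(2,2,6,6-tetramethylpiperidin-1-yl)oxymethyl]-2,3-dihydro-1-benzofuran-5-yl}-2,3-dihydro-1-benzofuran-3-yl]methyl pivalate | COc1cc([C@@H]2Oc3c(OC)cc([C@@H]4Oc5c(OC)cc(C=O)cc5[C@H]4COC(=O)C(C)(C)C)cc3[C@H]2CON6C(C)(C)CCCC6(C)C)ccc1OC(=O)C(C)(C)C | intermediate
23 | ethyl (E)-3-[(2R,3S)-7-methoxy-2-{(2R,3S)-7-methoxy-2-(3-methoxy-4-pivaloyloxyphenyl)-3-[(2,2,6,6-tetramethylpiperidin-1-yl)oxymethyl]-2,3-dihydro-1-benzofuran-5-yl}-3-(pivaloyloxymethyl)-2,3-dihydro-1-benzofuran-5-yl]prop-2-enoate | COc1cc([C@@H]2Oc3c(OC)cc([C@@H]4Oc5c(OC)cc(/C=C/C(=O)OCC)cc5[C@H]4COC(=O)C(C)(C)C)cc3[C@H]2CON6C(C)(C)CCCC6(C)C)ccc1OC(=O)C(C)(C)C | intermediate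
24 | ethyl (E)-3-[(2R,3S)-2-{(2R,3S)-3-(hydroxymethyl)-7-methoxy-2-(3-methoxy-4-pivaloyloxyphenyl)-2,3-dihydro-1-benzofuran-5-yl}-7-methoxy-3-(pivaloyloxymethyl)-2,3-dihydro-1-benzofuran-5-yl]prop-2-enoate | COc1cc([C@@H]2Oc3c(OC)cc([C@@H]4Oc5c(OC)cc(/C=C/C(=O)OCC)cc5[C@H]4COC(=O)C(C)(C)C)cc3[C@H]2CO)ccc1OC(=O)C(C)(C)C | intermediate
25 | 4-[(2R,3S)-3-(hydroxymethyl)-5-[(2R,3S)-3-(hydroxymethyl)-5-[(E)-3-hydroxyprop-1-enyl]-7-methoxy-2,3-dihydro-1-benzofuran-2-yl]-7-methoxy-2,3-dihydro-1-benzofuran-2-yl]-2-methoxyphenol (CNP0250921.1) | COc1cc([C@@H]2Oc3c(OC)cc([C@@H]4Oc5c(OC)cc(/C=C/CO)cc5[C@H]4CO)cc3[C@H]2CO)ccc1O | target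

## Step count and least certain steps

Total: 20 steps. Longest linear sequence: 15 steps (steps 1, 4 to 12, 16 to 20).

Step 12 (key step). The iodine-deactivated phenol may be oxidized slowly, leaving conversion incomplete. Quinone methide 15 may tautomerize to a stilbene before the phenol adds, which would erase C3'. The product phenol may be oxidized a second time, towards aromatization of the new ring. Fallback: the same O1'–C2' bond is closed by an ionic route that sets out from 7 (with 2 as partner) and returns at 16.
- Acid 7 would be coupled through 9 with (R)-4-benzyl-2-oxazolidinone to give (4R)-4-benzyl-3-(arylacetyl)oxazolidinone F1. The antipode of 8 is needed because the boron aldol and the alkylation use opposite enolate faces.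
- The dibutylboron (Z)-enolate of F1 (Bu2BOTf, i-Pr2NEt, CH2Cl2, −78 °C) would add to aldehyde 2 in an Evans syn aldol reaction through a Zimmerman–Traxler transition state, giving beta-hydroxy imide F2 with the required C3' configuration. Its carbinol centre is of no consequence.
- LiBH4 would give the 1,3-diol F3, and PivCl/pyridine at 0 °C would acylate the primary hydroxyl selectively to give hydroxy pivalate F4.
- 2 M HCl in THF would then remove the MOM ethers and the acetal and ionize the benzylic alcohol to the para-hydroxybenzyl cation (the protonated form of 15). The ring C phenol should capture it to give the trans ring of 16.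

Step 16. The 2,6-disubstituted aryloxide is a hindered, weak nucleophile, so attack on the allyl complex may be slow. Slow attack allows loss of branched selectivity, and re-ionization of the aryl ether product would erode the configuration at C2. Fallback: stereospecific displacement in place of catalysis, setting out from 16 and returning at 21. Vanillin would be pivaloylated to 4-formyl-2-methoxyphenyl pivalate F5. Enantioselective vinylation (Zn(CH=CH2)2 with a chiral amino alcohol ligand) would give (1S)-1-(3-methoxy-4-pivaloyloxyphenyl)prop-2-en-1-ol F6. A Mitsunobu reaction of 16 with F6 (PPh3, DIAD, toluene, 0 °C) should invert the carbinol centre and give the (R) ether 21; the electron-withdrawing pivalate tempers ionization of the activated alcohol.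

Step 17. Three processes may interfere: a 1,5-hydrogen shift from the doubly activated C2–H to the aryl radical, capture of the aryl radical by TEMPO before ring closure, and insufficient trans induction at C3. Fallback: the oxygen is installed through boron instead of a nitroxide, so that an ordinary reductive chain cyclization can be used; it sets out from 21 and returns at 24.
- Cross-metathesis of 21 with vinylboronic acid pinacol ester using the second-generation Grubbs catalyst (H2IMes)(PCy3)Cl2Ru=CHPh would give the (E)-alkenylboronate F7.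
- Bu3SnH/AIBN in toluene at 80 °C would close the ring through an alpha-boryl radical, whose larger alkene terminus should also reinforce the trans preference, giving the C9 boronate F8.
- NaBO3·4H2O in THF/H2O would oxidize the C–B bond to the aldehyde alcohol F9, and the Wittig reaction of step 18 applied to F9 would give 24.

Step 5. Transmetalation of the zinc enolate to the hindered ortho-alkoxy arylpalladium may be slow, which opens the way to protodehalogenation, and the zinc halide formed may loosen the acetal. Fallback: the two-carbon chain is introduced as an allyl group and cut down, setting out from 5 and returning at 7. Stille coupling of 5 with allyltributylstannane (Pd(PPh3)4, toluene, 100 °C) would give the allyl arene F10. Lemieux–Johnson cleavage (OsO4 cat., NaIO4, 2,6-lutidine, dioxane/H2O) would give the arylacetaldehyde F11, and Pinnick oxidation (NaClO2, NaH2PO4, 2-methyl-2-butene) would give acid 7.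

## Further compounds

F1 | step 12 | (4R)-4-benzyl-3-{2-[5-(5,5-dimethyl-1,3-dioxan-2-yl)-3-methoxy-2-(methoxymethoxy)phenyl]acetyl}-1,3-oxazolidin-2-one | O=C(Cc1cc(C2OCC(C)(C)CO2)cc(OC)c1OCOC)N1[C@H](Cc2ccccc2)COC1=O
F2 | step 12 | (4R)-4-benzyl-3-{(2R,3R)-2-[5-(5,5-dimethyl-1,3-dioxan-2-yl)-3-methoxy-2-(methoxymethoxy)phenyl]-3-hydroxy-3-[3-iodo-5-methoxy-4-(methoxymethoxy)phenyl]propanoyl}-1,3-oxazolidin-2-one | O=C([C@@H]([C@@H](O)c1cc(OC)c(OCOC)c(I)c1)c1cc(C2OCC(C)(C)CO2)cc(OC)c1OCOC)N1[C@H](Cc2ccccc2)COC1=O
F3 | step 12 | (1R,2S)-2-[5-(5,5-dimethyl-1,3-dioxan-2-yl)-3-methoxy-2-(methoxymethoxy)phenyl]-1-[3-iodo-5-methoxy-4-(methoxymethoxy)phenyl]propane-1,3-diol | OC[C@@H]([C@@H](O)c1cc(OC)c(OCOC)c(I)c1)c1cc(C2OCC(C)(C)CO2)cc(OC)c1OCOC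
F4 | step 12 | (2S,3R)-2-[5-(5,5-dimethyl-1,3-dioxan-2-yl)-3-methoxy-2-(methoxymethoxy)phenyl]-3-hydroxy-3-[3-iodo-5-methoxy-4-(methoxymethoxy)phenyl]propyl pivalate | CC(C)(C)C(=O)OC[C@@H]([C@@H](O)c1cc(OC)c(OCOC)c(I)c1)c1cc(C2OCC(C)(C)CO2)cc(OC)c1OCOC
F5 | step 16 | 4-formyl-2-methoxyphenyl pivalate | COc1cc(C=O)ccc1OC(=O)C(C)(C)C
F6 | step 16 | (1S)-1-(3-methoxy-4-pivaloyloxyphenyl)prop-2-en-1-ol | C=C[C@H](O)c1ccc(OC(=O)C(C)(C)C)c(OC)c1
F7 | step 17 | (E)-alkenylboronate of 21: [(2R,3S)-5-formyl-2-{3-iodo-5-methoxy-4-[(1R,2E)-1-(3-methoxy-4-pivaloyloxyphenyl)-3-(4,4,5,5-tetramethyl-1,3,2-dioxaborolan-2-yl)prop-2-enyloxy]phenyl}-7-methoxy-2,3-dihydro-1-benzofuran-3-yl]methyl pivalate | CC1(C)OB(OC1(C)C)/C=C/[C@@H](Oc2c(OC)cc(cc2I)[C@@H]2Oc3c(OC)cc(C=O)cc3[C@H]2COC(=O)C(C)(C)C)c2ccc(OC(=O)C(C)(C)C)c(OC)c2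
F8 | step 17 | trans bis(dihydrobenzofuran) with C9 as the pinacol boronate (C5' aldehyde, C9' pivalate, ring A pivalate) | COc1cc([C@@H]2Oc3c(OC)cc([C@@H]4Oc5c(OC)cc(C=O)cc5[C@H]4COC(=O)C(C)(C)C)cc3[C@H]2CB6OC(C)(C)C(C)(C)O6)ccc1OC(=O)C(C)(C)C
F9 | step 17 | [(2R,3S)-5-formyl-2-{(2R,3S)-3-(hydroxymethyl)-7-methoxy-2-(3-methoxy-4-pivaloyloxyphenyl)-2,3-dihydro-1-benzofuran-5-yl}-7-methoxy-2,3-dihydro-1-benzofuran-3-yl]methyl pivalate | COc1cc([C@@H]2Oc3c(OC)cc([C@@H]4Oc5c(OC)cc(C=O)cc5[C@H]4COC(=O)C(C)(C)C)cc3[C@H]2CO)ccc1OC(=O)C(C)(C)C
F10 | step 5 | 2-[3-allyl-5-methoxy-4-(methoxymethoxy)phenyl]-5,5-dimethyl-1,3-dioxane | C=CCc1cc(C2OCC(C)(C)CO2)cc(OC)c1OCOC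
F11 | step 5 | 2-[5-(5,5-dimethyl-1,3-dioxan-2-yl)-3-methoxy-2-(methoxymethoxy)phenyl]acetaldehyde | O=CCc1cc(C2OCC(C)(C)CO2)cc(OC)c1OCOC
A1 | alternative 1 | ring C aryldiazoacetate, lactic pyrrolidide ester (lactamide stereochemistry not shown here or in A2), O-benzylated by C5 of bis-TBS unit 1 (aryl bromide) | COc1cc([C@@H]2Oc3c(OC)cc(COc5c(OC)cc(Br)cc5C(=[N+]=[N-])C(=O)OC(C)C(=O)N6CCCC6)cc3[C@H]2CO[Si](C)(C)C(C)(C)C)ccc1O[Si](C)(C)C(C)(C)C
A2 | alternative 1 | trans bis(dihydrobenzofuran) C3' lactamide ester (bis-TBS, aryl bromide) | COc1cc([C@@H]2Oc3c(OC)cc([C@@H]4Oc5c(OC)cc(Br)cc5[C@H]4C(=O)OC(C)C(=O)N6CCCC6)cc3[C@H]2CO[Si](C)(C)C(C)(C)C)ccc1O[Si](C)(C)C(C)(C)C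
A3 | alternative 2 | ring B aryl iodide (R)-1-arylallyl ether of bis-TBS unit 2 (ring A pivalate) | C=C[C@@H](Oc1c(OC)cc(cc1I)[C@@H]1Oc2c(OC)cc(/C=C/CO[Si](C)(C)C(C)(C)C)cc2[C@H]1CO[Si](C)(C)C(C)(C)C)c1ccc(OC(=O)C(C)(C)C)c(OC)c1
A4 | alternative 2 | trans bis(dihydrobenzofuran) with C9 as the TEMPO alkoxyamine (ring A pivalate, bis-TBS) | COc1cc([C@@H]2Oc3c(OC)cc([C@@H]4Oc5c(OC)cc(/C=C/CO[Si](C)(C)C(C)(C)C)cc5[C@H]4CO[Si](C)(C)C(C)(C)C)cc3[C@H]2CON6C(C)(C)CCCC6(C)C)ccc1OC(=O)C(C)(C)C
A5 | alternative 3 | (2R)-6-bromo-8-methoxyflavanone whose 2-aryl group is ring B of diacetylated unit 1 | COc1cc([C@@H]2Oc3c(OC)cc([C@H]4CC(=O)c5cc(Br)cc(OC)c5O4)cc3[C@H]2COC(C)=O)ccc1OC(C)=O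
A6 | alternative 3 | trans bis(dihydrobenzofuran) C3' methyl ester (diacetate, aryl bromide) | COc1cc([C@@H]2Oc3c(OC)cc([C@@H]4Oc5c(OC)cc(Br)cc5[C@H]4C(=O)OC)cc3[C@H]2COC(C)=O)ccc1OC(C)=O
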